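**Assumption:** the target has no stereocentre and its SMILES carries no axial descriptor, so the aryl–naphthalene axis is taken as not configurationally fixed; the racemic sp3 centre of compounds 7–11 disappears on aromatisation, and bromide 4 is taken as a catalogue compound.

## Retrosynthetic overview

1. Target ⇐ hydrogenolysis of its tetra-O-benzyl ether; the three benzene rings are bought (ring A = trioxygenated benzo ring, ring C = 4-hydroxy-2-methoxyphenyl, ring D = catechol).
2. Ring B (the second naphthalene ring) is the only ring built, and it is built last: the C1–C8a bond is closed by a reversed-polarity α-arylation, in which the methyl-ketone α-carbon acts as an enolonium (silyl enol ether plus trivalent iodine) and is attacked by the free ortho C–H of ring A.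
3. The exocyclic benzylidene of the cyclised ketone then tautomerises into the ring, so aromatisation to the 2-naphthol needs no separate oxidant.
4. The cyclisation precursor, an α-(diarylmethyl)-α-benzylidene methyl ketone, comes from a one-pot aryl Grignard conjugate addition / Horner–Wadsworth–Emmons olefination on a phosphono-enone.
5. The phosphono-enone comes from Knoevenagel condensation of O-benzylsyringaldehyde with dimethyl (2-oxopropyl)phosphonate.

## Route

**Step 1**
Reactants: 1 4-(benzyloxy)-3,5-dimethoxybenzaldehyde; 2 dimethyl (2-oxopropyl)phosphonate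
Product: 3 dimethyl {1-[4-(benzyloxy)-3,5-dimethoxyphenyl]-3-oxobut-1-en-2-yl}phosphonate (E/Z mixture)
Conditions: piperidine (20 mol %), AcOH (20 mol %), toluene, reflux, Dean–Stark
Reagents that add atoms: none
Why: Knoevenagel condensation of the doubly activated methylene of the β-ketophosphonate with the aryl aldehyde, driven by azeotropic removal of water; the alkene geometry is irrelevant because it is consumed in step 2.

**Step 2**
Reactants: 3 dimethyl {1-[4-(benzyloxy)-3,5-dimethoxyphenyl]-3-oxobut-1-en-2-yl}phosphonate; 4 4-(benzyloxy)-1-bromo-2-methoxybenzene; 5 3,4-bis(benzyloxy)benzaldehyde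
Product: 8 4-[3,4-bis(benzyloxy)phenyl]-3-{[4-(benzyloxy)-3,5-dimethoxyphenyl][4-(benzyloxy)-2-methoxyphenyl]methyl}but-3-en-2-one (racemic; E/Z mixture), via aryl Grignard reagent 6 (not isolated), via bromomagnesium phosphonoenolate 7 (not isolated)
Conditions: 4, Mg, THF, 45 °C; then 3, CuBr·SMe2 (10 mol %), THF, −40 → 0 °C; then 5, 0 °C → reflux; aq. NH4Cl
Reagents that add atoms: none
Why: Copper-catalysed conjugate addition of the aryl Grignard reagent to the doubly activated alkene gives a chelated β-ketophosphonate enolate that olefinates aldehyde 5 in the same pot (tandem Michael addition / Horner–Wadsworth–Emmons reaction); the new diarylmethine centre is racemic and, like the alkene geometry, is erased when ring B aromatises.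

**Step 3**
Reactants: 8 4-[3,4-bis(benzyloxy)phenyl]-3-{[4-(benzyloxy)-3,5-dimethoxyphenyl][4-(benzyloxy)-2-methoxyphenyl]methyl}but-3-en-2-one
Product: 12 7-(benzyloxy)-3-[3,4-bis(benzyloxy)benzyl]-4-[4-(benzyloxy)-2-methoxyphenyl]-6,8-dimethoxynaphthalen-2-ol, via silyl dienol ether 9 (not isolated), via trivalent-iodine enolonium species 10 (not isolated), via benzylidene tetralone 11 (not isolated)
Conditions: LiN(SiMe3)2, Me3SiCl, THF, −78 °C; evaporate, pentane, filter; crude 9 added dropwise to PhI(OH)OTs (1.0 equiv), BF3·OEt2 (1.5 equiv), CH2Cl2, −78 °C → rt, 3 h; aq. Na2S2O3/NaHCO3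
Reagents that add atoms: none
Why: Proposed new method: silicon-to-iodine exchange of the kinetic silyl dienol ether 9 with BF3-activated PhI(OH)OTs gives the O-bound trivalent-iodine enolate 10, an enolonium whose CH2 terminus is electrophilic; the free ortho C–H of ring A (ortho and para to two OMe groups, six-membered transition state) attacks it with loss of PhI to give 11, and the TsOH/BF3 present then enolises 11, protonates the benzylidene carbon and removes the C4 proton to give the aromatic 2-naphthol 12; the closest known reactions are the intermolecular α-arylation of ketone-derived enolonium species with electron-rich arenes, the acid-promoted Ar2-6 cyclisation of α-diazoketones to 2-tetralones, and the isomerisation of 2-benzylidene-1-tetralones to 2-benzyl-1-naphthols.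

**Step 4**
Reactants: 12 7-(benzyloxy)-3-[3,4-bis(benzyloxy)benzyl]-4-[4-(benzyloxy)-2-methoxyphenyl]-6,8-dimethoxynaphthalen-2-ol
Product: 13 3-(3,4-dihydroxybenzyl)-4-(4-hydroxy-2-methoxyphenyl)-6,8-dimethoxynaphthalene-2,7-diol (CNP0000244.0)
Conditions: H2 (1 atm), Pd/C (10 wt %), THF/MeOH, rt, under argon on work-up
Reagents that add atoms: none
Why: Catalytic hydrogenolysis cleaves the four aryl benzyl ethers, while the naphthalene core, the three methyl ethers and the diarylmethane CH2 are inert at 1 atm and room temperature.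

## Compound list

1 | 4-(benzyloxy)-3,5-dimethoxybenzaldehyde | COc1cc(C=O)cc(OC)c1OCc1ccccc1 | starting material
2 | dimethyl (2-oxopropyl)phosphonate | CC(=O)CP(=O)(OC)OC | starting material
3 | dimethyl {1-[4-(benzyloxy)-3,5-dimethoxyphenyl]-3-oxobut-1-en-2-yl}phosphonate (E/Z mixture) | CC(=O)C(=Cc1cc(OC)c(OCc2ccccc2)c(OC)c1)P(=O)(OC)OC | intermediate
4 | 4-(benzyloxy)-1-bromo-2-methoxybenzene | COc1cc(OCc2ccccc2)ccc1Br | starting material
5 | 3,4-bis(benzyloxy)benzaldehyde | O=Cc1ccc(OCc2ccccc2)c(OCc2ccccc2)c1 | starting material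
6 | [4-(benzyloxy)-2-methoxyphenyl]magnesium bromide | COc1cc(OCc2ccccc2)ccc1[Mg]Br | intermediate
7 | bromomagnesium enolate of dimethyl {1-[4-(benzyloxy)-3,5-dimethoxyphenyl]-1-[4-(benzyloxy)-2-methoxyphenyl]-3-oxobutan-2-yl}phosphonate (racemic) | CC(O[Mg]Br)=C(P(=O)(OC)OC)C(c1cc(OC)c(OCc2ccccc2)c(OC)c1)c1ccc(OCc2ccccc2)cc1OC | intermediate
8 | 4-[3,4-bis(benzyloxy)phenyl]-3-{[4-(benzyloxy)-3,5-dimethoxyphenyl][4-(benzyloxy)-2-methoxyphenyl]methyl}but-3-en-2-one (racemic; E/Z mixture) | CC(=O)C(=Cc1ccc(OCc2ccccc2)c(OCc2ccccc2)c1)C(c1cc(OC)c(OCc2ccccc2)c(OC)c1)c1ccc(OCc2ccccc2)cc1OC | intermediate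
9 | trimethylsilyl dienol ether of 8: {[4-(3,4-bis(benzyloxy)phenyl)-3-(diarylmethyl)buta-1,3-dien-2-yl]oxy}trimethylsilane (racemic) | C=C(O[Si](C)(C)C)C(=Cc1ccc(OCc2ccccc2)c(OCc2ccccc2)c1)C(c1cc(OC)c(OCc2ccccc2)c(OC)c1)c1ccc(OCc2ccccc2)cc1OC | intermediate
10 | enolonium species: O-[phenyl(tosyloxy)iodanyl] dienolate of 8 (racemic; BF3-activated) | C=C(OI(OS(=O)(=O)c1ccc(C)cc1)c1ccccc1)C(=Cc1ccc(OCc2ccccc2)c(OCc2ccccc2)c1)C(c1cc(OC)c(OCc2ccccc2)c(OC)c1)c1ccc(OCc2ccccc2)cc1OC | intermediate
11 | 7-(benzyloxy)-3-[3,4-bis(benzyloxy)benzylidene]-4-[4-(benzyloxy)-2-methoxyphenyl]-6,8-dimethoxy-3,4-dihydronaphthalen-2(1H)-one (racemic; E/Z mixture) | O=C1Cc2c(OC)c(OCc3ccccc3)c(OC)cc2C(c2ccc(OCc3ccccc3)cc2OC)C1=Cc1ccc(OCc2ccccc2)c(OCc2ccccc2)c1 | intermediate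
12 | 7-(benzyloxy)-3-[3,4-bis(benzyloxy)benzyl]-4-[4-(benzyloxy)-2-methoxyphenyl]-6,8-dimethoxynaphthalen-2-ol | COc1cc(OCc2ccccc2)ccc1-c1c(Cc2ccc(OCc3ccccc3)c(OCc3ccccc3)c2)c(O)cc2c(OC)c(OCc3ccccc3)c(OC)cc12 | intermediate
13 | 3-(3,4-dihydroxybenzyl)-4-(4-hydroxy-2-methoxyphenyl)-6,8-dimethoxynaphthalene-2,7-diol | COc1cc(O)ccc1-c1c(Cc2ccc(O)c(O)c2)c(O)cc2c(OC)c(O)c(OC)cc12 | target

## Step count

Total steps: 4. Longest linear sequence: 4 (1 → 3 → 8 → 12 → 13).

## Steps most likely to fail, with fallbacks

**Step 3 (enolonium ring closure).** The risks are: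
- ipso attack of ring C on the enolonium, which would give a spiro ketone (the unsubstituted, doubly activated ring A position and the six-membered closure should win, but this is not proven);
- attack by ring D from the isomer of 8 in which ring D is cis to the acyl group;
- α-tosyloxylation of the ketone;
- over-oxidation of the electron-rich naphthol by residual oxidant.

The fallback uses an oxidant-free enolonium equivalent. It sets out from 8. Detrifluoroacetylative diazo transfer (LiN(SiMe3)2, CF3CO2CH2CF3, THF, −78 °C) gives the trifluoroacetyl diketone 6-[3,4-bis(benzyloxy)phenyl]-5-{[4-(benzyloxy)-3,5-dimethoxyphenyl][4-(benzyloxy)-2-methoxyphenyl]methyl}-1,1,1-trifluorohex-5-ene-2,4-dione F1, which is not isolated. Treatment with MsN3, Et3N and H2O in MeCN at rt gives the α′-diazo enone 4-[3,4-bis(benzyloxy)phenyl]-3-{[4-(benzyloxy)-3,5-dimethoxyphenyl][4-(benzyloxy)-2-methoxyphenyl]methyl}-1-diazobut-3-en-2-one F2. TFA (5 equiv) in CH2Cl2 at −20 °C → rt then protonates the diazo carbon, and ring A displaces N2 in an Ar2-6 cyclisation to give 11, which tautomerises in the acid (if that lags, catalytic RhCl3·3H2O in EtOH at reflux). The fallback comes back to the route at 12.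

**Step 2 (tandem conjugate addition / olefination).** The risk is that the hindered tertiary phosphonoenolate 7 olefinates the electron-rich aldehyde 5 slowly or not at all. The fallback replaces the arylidene olefination by methylenation followed by a Mizoroki–Heck arylation. It sets out from 3 and 4 and proceeds as before through 6 to 7, but 7 is quenched with aq. NH4Cl to isolate the β-ketophosphonate dimethyl {1-[4-(benzyloxy)-3,5-dimethoxyphenyl]-1-[4-(benzyloxy)-2-methoxyphenyl]-3-oxobutan-2-yl}phosphonate F3. Olefination with unhindered aqueous formaldehyde (C=O; K2CO3, THF/H2O, rt) gives the α-methylene ketone 3-{[4-(benzyloxy)-3,5-dimethoxyphenyl][4-(benzyloxy)-2-methoxyphenyl]methyl}but-3-en-2-one F4. Heck coupling of F4 with 4-bromo-1,2-bis(benzyloxy)benzene (Brc1ccc(OCc2ccccc2)c(OCc2ccccc2)c1; Pd(OAc)2, P(o-tol)3, Et3N, DMF, 100 °C) places ring D on the terminal carbon, and β-hydride elimination toward the new benzylic CH gives the conjugated arylidene. The fallback comes back to the route at 8.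

**Step 4 (global debenzylation).** The risks are catalyst poisoning by traces of iodobenzene or sulfur carried over from step 3, incomplete removal of the fourth benzyl group, and air oxidation of the catechol/naphthol product. The fallback replaces hydrogenolysis by Lewis-acid dealkylation with a cation scavenger: from 12, BCl3 with pentamethylbenzene in CH2Cl2 at −78 °C removes the four benzyl groups as benzylpentamethylbenzene and spares the aryl methyl ethers. No new compound is made (F0), and the fallback comes back to the route at 13.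

## Further compounds

F1 | step 3 | 6-[3,4-bis(benzyloxy)phenyl]-5-{[4-(benzyloxy)-3,5-dimethoxyphenyl][4-(benzyloxy)-2-methoxyphenyl]methyl}-1,1,1-trifluorohex-5-ene-2,4-dione | O=C(CC(=O)C(F)(F)F)C(=Cc1ccc(OCc2ccccc2)c(OCc2ccccc2)c1)C(c1cc(OC)c(OCc2ccccc2)c(OC)c1)c1ccc(OCc2ccccc2)cc1OC
F2 | step 3 | 4-[3,4-bis(benzyloxy)phenyl]-3-{[4-(benzyloxy)-3,5-dimethoxyphenyl][4-(benzyloxy)-2-methoxyphenyl]methyl}-1-diazobut-3-en-2-one | [N-]=[N+]=CC(=O)C(=Cc1ccc(OCc2ccccc2)c(OCc2ccccc2)c1)C(c1cc(OC)c(OCc2ccccc2)c(OC)c1)c1ccc(OCc2ccccc2)cc1OC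
F3 | step 2 | dimethyl {1-[4-(benzyloxy)-3,5-dimethoxyphenyl]-1-[4-(benzyloxy)-2-methoxyphenyl]-3-oxobutan-2-yl}phosphonate | CC(=O)C(P(=O)(OC)OC)C(c1cc(OC)c(OCc2ccccc2)c(OC)c1)c1ccc(OCc2ccccc2)cc1OC
F4 | step 2 | 3-{[4-(benzyloxy)-3,5-dimethoxyphenyl][4-(benzyloxy)-2-methoxyphenyl]methyl}but-3-en-2-one | CC(=O)C(=C)C(c1cc(OC)c(OCc2ccccc2)c(OC)c1)c1ccc(OCc2ccccc2)cc1OC
F0 | step 4 | none | none
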